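**Plan**

1. Retrosynthesis: the biaryl C–C bond is cut last (Suzuki–Miyaura) into two regioisomeric iodophenols, both made from one mono-benzyl olivil 21. In 21 the aryl–CH2 bond (aryllithium onto a lactone C=O, then quinone-methide deoxygenation) and the tertiary C–OH (bridgehead enolate oxidation) are cut, then the ring O–CH(Ar) and ring CH2–C(quaternary) bonds, which leaves formaldehyde and a cyclopropane-fused γ-lactone.
2. Forward: (Z)-cinnamyl diazoacetate → intramolecular cyclopropanation (cyclopropane and lactone rings) → formal [3+2] addition of formaldehyde across the donor–acceptor C–C bond (oxolane ring; the cyclopropane is consumed) → hydroxylation → lactone opening by ArLi (tether removed) → benzylic deoxygenation → phenol-directed iodinations → borylation/Suzuki–Miyaura → hydrogenolysis.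
3. Enabling feature: in each oxolane the O-bearing benzylic carbon C5 carries a 4-oxygenated 3-methoxyphenyl donor and lies 1,3 to the carbinol carbon C3, whose benzyl carbon can serve as a lactone carbonyl (acceptor) tied to the cis CH2OH oxygen on C4.
4. Stereochemistry: C4 comes from the catalyst-controlled cyclopropanation, C5 from the Z-alkene geometry plus inversion in the key step, C3 from the enforced cis fusion of the bicyclic lactone; all six centres of the target derive from the single intermediate 21.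

Key step: step 5

Remark: the antipode of the dirhodium carboxamidate in step 4 is chosen so that lactone 9 is (1S,5R,6S); Rh2(5R-MEPY)4 is assumed to be that antipode, and the mirror-image catalyst would be used otherwise.

**Route**

Step 1
Reactants: 1 4-(benzyloxy)-3-methoxybenzaldehyde; 2 methyl bis(2,2,2-trifluoroethyl)phosphonoacetate
Product: 3 methyl (2Z)-3-[4-(benzyloxy)-3-methoxyphenyl]prop-2-enoate
Conditions: KN(SiMe3)2, 18-crown-6, THF, −78 °C
Reagents that add atoms: methyl bis(2,2,2-trifluoroethyl)phosphonoacetate (2), COC(=O)CP(=O)(OCC(F)(F)F)OCC(F)(F)F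
Why: Still–Gennari olefination, in which the electron-poor phosphonate and the dissociated potassium enolate make elimination from the kinetic adduct fast and should give the Z-enoate.

Step 2
Reactants: 3 methyl (2Z)-3-[4-(benzyloxy)-3-methoxyphenyl]prop-2-enoate
Product: 4 (2Z)-3-[4-(benzyloxy)-3-methoxyphenyl]prop-2-en-1-ol
Conditions: i-Bu2AlH (2.2 equiv), CH2Cl2, −78 °C
Reagents that add atoms: none
Why: 1,2-reduction of the enoate by the aluminium hydride should give the allylic alcohol with the Z geometry unchanged and the benzyl ether untouched.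

Step 3
Reactants: 4 (2Z)-3-[4-(benzyloxy)-3-methoxyphenyl]prop-2-en-1-ol; 5 bromoacetyl bromide; 6 N,N'-bis(p-toluenesulfonyl)hydrazine
Product: 8 (2Z)-3-[4-(benzyloxy)-3-methoxyphenyl]prop-2-en-1-yl diazoacetate, via bromoacetate 7 (not isolated)
Conditions: 5, NaHCO3, MeCN, 0 °C; then 6, DBU, THF, 0 °C
Reagents that add atoms: bromoacetyl bromide (5), BrCC(Br)=O; N,N'-bis(p-toluenesulfonyl)hydrazine (6), Cc1ccc(cc1)S(=O)(=O)NNS(=O)(=O)c1ccc(C)cc1
Why: O-acylation followed by N-alkylation of the bis-sulfonyl hydrazide and base-induced loss of two sulfinates (a Bamford–Stevens-type elimination) should give the diazoacetate under conditions mild enough for the Z-allylic ester.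

Step 4
Reactants: 8 (2Z)-3-[4-(benzyloxy)-3-methoxyphenyl]prop-2-en-1-yl diazoacetate
Product: 9 (1S,5R,6S)-6-[4-(benzyloxy)-3-methoxyphenyl]-3-oxabicyclo[3.1.0]hexan-2-one (aryl endo, cis to the lactone ring)
Conditions: Rh2(5R-MEPY)4 [dirhodium tetrakis(methyl (5R)-2-oxopyrrolidine-5-carboxylate)] (1 mol %), CH2Cl2, reflux, slow addition of 8
Reagents that add atoms: none
Why: intramolecular cyclopropanation by the chiral dirhodium carboxamidate carbenoid, in which the Z geometry is transferred stereospecifically (aryl endo) and the catalyst selects the alkene face, so both ring-fusion centres are set under catalyst control.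

Step 5
Reactants: 9 (1S,5R,6S)-6-[4-(benzyloxy)-3-methoxyphenyl]-3-oxabicyclo[3.1.0]hexan-2-one; 10 formaldehyde (supplied as paraformaldehyde)
Product: 11 (1R,5R,6S)-6-[4-(benzyloxy)-3-methoxyphenyl]-3,7-dioxabicyclo[3.3.0]octan-2-one (cis-fused, aryl exo)
Conditions: (CH2O)n (5 equiv), Sc(OTf)3 (10 mol %), 4 Å MS, CH2Cl2, −20 °C to rt
Reagents that add atoms: formaldehyde (10), C=O
Why: Sc(OTf)3 on the lactone carbonyl polarises the C1–C6 bond of 9, which joins the acceptor carbon (α to the lactone) to the donor carbon (bearing the 4-benzyloxy-3-methoxyphenyl ring); the formaldehyde oxygen attacks the benzylic carbon from the side opposite the breaking bond, and the lactone enolate then closes on the O-alkylated oxocarbenium carbon, so the ring CH2–C and O–CH(Ar) bonds form in one operation. The closest known reaction type is the Lewis-acid-catalysed formal [3+2] cycloaddition of aryl-donor cyclopropane esters with aldehydes, which gives tetrahydrofurans with inversion at the donor carbon. The oxolane closes by an intermolecular SN2-like C–O bond formation followed by a 5-(enolexo)-endo-trig aldol-type C–C closure. The former cyclopropane carbon C1 becomes a bridgehead of a bicyclo[3.3.0] system, so the lactone tether allows only the cis fusion; the benzylic centre is set by inversion, which turns the endo aryl of 9 into the exo aryl of 11 (aryl trans to the CH2O branch), and the exo face is also the less hindered one should the opening become SN1-like; the CH(CH2O) centre is not touched. The step needs cleavage of the donor–acceptor C–C bond rather than the other two ring bonds, and O-attack of formaldehyde rather than hydroxymethylation of the electron-rich arene; the first is secured by the vicinal push–pull substitution, the second by the mild Lewis acid, the low temperature and the fast intramolecular collapse of the zwitterion.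

Step 6
Reactants: 11 (1R,5R,6S)-6-[4-(benzyloxy)-3-methoxyphenyl]-3,7-dioxabicyclo[3.3.0]octan-2-one; 12 2-(phenylsulfonyl)-3-phenyloxaziridine
Product: 13 (1S,5R,6S)-6-[4-(benzyloxy)-3-methoxyphenyl]-1-hydroxy-3,7-dioxabicyclo[3.3.0]octan-2-one
Conditions: KN(SiMe3)2, THF, −78 °C; then 12, −78 °C; aq NH4Cl
Reagents that add atoms: 2-(phenylsulfonyl)-3-phenyloxaziridine (12), O=S(=O)(c1ccccc1)N1OC1c1ccccc1
Why: electrophilic hydroxylation of the lactone enolate by the N-sulfonyloxaziridine; the enolate carbon is a bridgehead, so oxygen can only enter with retention of the cis fusion (OH trans to the CH2O branch), and β-alkoxide loss is stereoelectronically disfavoured because the ring C–O bond lies in the enolate plane.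

Step 7
Reactants: 14 4-bromo-2-methoxyphenol; 15 tert-butyldimethylsilyl chloride
Product: 16 (4-bromo-2-methoxyphenoxy)(tert-butyl)dimethylsilane
Conditions: imidazole, DMF, rt
Reagents that add atoms: tert-butyldimethylsilyl chloride (15), CC(C)(C)[Si](C)(C)Cl
Why: standard imidazole-mediated O-silylation of a phenol, giving a base-labile mask that survives bromine–lithium exchange.

Step 8
Reactants: 13 (1S,5R,6S)-6-[4-(benzyloxy)-3-methoxyphenyl]-1-hydroxy-3,7-dioxabicyclo[3.3.0]octan-2-one; 16 (4-bromo-2-methoxyphenoxy)(tert-butyl)dimethylsilane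
Product: 18 {(3S,4R,5S)-5-[4-(benzyloxy)-3-methoxyphenyl]-3-hydroxy-4-(hydroxymethyl)oxolan-3-yl}{4-[(tert-butyldimethylsilyl)oxy]-3-methoxyphenyl}methanone (open form of its cyclic hemiketal), via aryllithium 17 (not isolated)
Conditions: 16 (2.5 equiv), n-BuLi (2.5 equiv), THF, −78 °C; then 13, −78 °C; aq NH4Cl
Reagents that add atoms: none
Why: bromine–lithium exchange followed by single addition of the aryllithium to the lactone carbonyl; one equivalent is consumed by the tertiary OH, the chelated lithium hemiketal alkoxide should not collapse at −78 °C, and no stereocentre is involved.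

Step 9
Reactants: 18 {(3S,4R,5S)-5-[4-(benzyloxy)-3-methoxyphenyl]-3-hydroxy-4-(hydroxymethyl)oxolan-3-yl}{4-[(tert-butyldimethylsilyl)oxy]-3-methoxyphenyl}methanone
Product: 21 (3S,4R,5S)-5-[4-(benzyloxy)-3-methoxyphenyl]-3-[(4-hydroxy-3-methoxyphenyl)methyl]-4-(hydroxymethyl)oxolan-3-ol, via benzylic alcohol 19 (not isolated), via quinone methide 20 (not isolated)
Conditions: NaBH4, EtOH, 0 °C; then NaBH4 (excess), 2 M aq NaOH, 70 °C
Reagents that add atoms: none
Why: carbonyl reduction, then alkaline cleavage of the aryl silyl ether and expulsion of the benzylic hydroxide by the para-phenoxide give a p-quinone methide (the intermediate type of lignan biosynthesis) that borohydride reduces by 1,6-addition, a known reduction of p-hydroxyaryl carbinols to methylene; the oxolane benzylic C–O cannot ionise because its aryl ring is benzyl-protected.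

Step 10
Reactants: 21 (3S,4R,5S)-5-[4-(benzyloxy)-3-methoxyphenyl]-3-[(4-hydroxy-3-methoxyphenyl)methyl]-4-(hydroxymethyl)oxolan-3-ol; 22 iodine
Product: 23 (3S,4R,5S)-5-[4-(benzyloxy)-3-methoxyphenyl]-3-[(4-hydroxy-3-iodo-5-methoxyphenyl)methyl]-4-(hydroxymethyl)oxolan-3-ol
Conditions: I2 (1.05 equiv), NaHCO3, THF/H2O, 0 °C
Reagents that add atoms: iodine (22), II
Why: electrophilic iodination through the phenoxide, which directs to the only free ortho position (para carries the side chain, the other ortho the methoxy group), while the benzyl-ether ring is far less reactive.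

Step 11
Reactants: 21 (3S,4R,5S)-5-[4-(benzyloxy)-3-methoxyphenyl]-3-[(4-hydroxy-3-methoxyphenyl)methyl]-4-(hydroxymethyl)oxolan-3-ol; 24 acetic anhydride
Product: 25 4-{[(3S,4R,5S)-5-[4-(benzyloxy)-3-methoxyphenyl]-3-hydroxy-4-(hydroxymethyl)oxolan-3-yl]methyl}-2-methoxyphenyl acetate
Conditions: Ac2O (1.1 equiv), K2CO3, acetone, 0 °C
Reagents that add atoms: acetic anhydride (24), CC(=O)OC(C)=O
Why: phenoxide-selective O-acylation, since carbonate deprotonates only the phenol, leaving the primary and tertiary alcohols free.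

Step 12
Reactants: 25 4-{[(3S,4R,5S)-5-[4-(benzyloxy)-3-methoxyphenyl]-3-hydroxy-4-(hydroxymethyl)oxolan-3-yl]methyl}-2-methoxyphenyl acetate
Product: 26 4-{[(3S,4R,5S)-3-hydroxy-5-(4-hydroxy-3-methoxyphenyl)-4-(hydroxymethyl)oxolan-3-yl]methyl}-2-methoxyphenyl acetate
Conditions: H2 (1 atm), Pd/C, EtOAc, rt, stopped after one equivalent of H2
Reagents that add atoms: none
Why: hydrogenolysis of the benzyl aryl ether is faster than that of the cyclic benzylic ether and leaves the aryl acetate intact, which exchanges the protecting pattern of the two phenols.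

Step 13
Reactants: 26 4-{[(3S,4R,5S)-3-hydroxy-5-(4-hydroxy-3-methoxyphenyl)-4-(hydroxymethyl)oxolan-3-yl]methyl}-2-methoxyphenyl acetate; 22 iodine
Product: 27 4-{[(3S,4R,5S)-3-hydroxy-5-(4-hydroxy-3-iodo-5-methoxyphenyl)-4-(hydroxymethyl)oxolan-3-yl]methyl}-2-methoxyphenyl acetate
Conditions: I2 (1.05 equiv), NaHCO3, THF/H2O, 0 °C
Reagents that add atoms: iodine (22), II
Why: the same phenoxide-directed ortho-iodination, now on the 5-aryl ring, because the acetylated ring is deactivated.

Step 14
Reactants: 23 (3S,4R,5S)-5-[4-(benzyloxy)-3-methoxyphenyl]-3-[(4-hydroxy-3-iodo-5-methoxyphenyl)methyl]-4-(hydroxymethyl)oxolan-3-ol; 27 4-{[(3S,4R,5S)-3-hydroxy-5-(4-hydroxy-3-iodo-5-methoxyphenyl)-4-(hydroxymethyl)oxolan-3-yl]methyl}-2-methoxyphenyl acetate; 28 bis(pinacolato)diboron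
Product: 31 mono-benzyl ether of the target (benzyl on the phenol of the 5-aryl ring of the half that is joined through its benzyl ring), via boronate 29 (not isolated), via biaryl acetate 30 (not isolated)
Conditions: 23, 28, KOAc, PdCl2(dppf), 1,4-dioxane, 85 °C; then 27, Pd(OAc)2, SPhos, 3 M aq K3PO4, 80 °C
Reagents that add atoms: bis(pinacolato)diboron (28), CC1(C)OB(OC1(C)C)B1OC(C)(C)C(C)(C)O1 (its boryl group is carried only by intermediate 29)
Why: Miyaura borylation followed in the same flask by Suzuki–Miyaura coupling; the two iodine atoms mark the carbons ortho to OH, which fixes the biaryl regiochemistry, and the hot aqueous phosphate should also hydrolyse the aryl acetate.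

Step 15
Reactants: 31 mono-benzyl ether of the target
Product: 32 CNP0269573.1
Conditions: H2 (1 atm), Pd/C, EtOAc/MeOH, rt
Reagents that add atoms: none
Why: hydrogenolysis of the last benzyl aryl ether under neutral conditions, which avoids the acid-induced cyclisation known for olivil-type oxolanes and should leave the two ring benzylic ethers intact if stopped on uptake of one equivalent.

**Compound list**

1 | 4-(benzyloxy)-3-methoxybenzaldehyde | O=Cc1ccc(OCc2ccccc2)c(OC)c1 | starting material
2 | methyl bis(2,2,2-trifluoroethyl)phosphonoacetate | COC(=O)CP(=O)(OCC(F)(F)F)OCC(F)(F)F | starting material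
3 | methyl (2Z)-3-[4-(benzyloxy)-3-methoxyphenyl]prop-2-enoate | COC(=O)/C=C\c1ccc(OCc2ccccc2)c(OC)c1 | intermediate
4 | (2Z)-3-[4-(benzyloxy)-3-methoxyphenyl]prop-2-en-1-ol | OC/C=C\c1ccc(OCc2ccccc2)c(OC)c1 | intermediate
5 | bromoacetyl bromide | BrCC(Br)=O | starting material
6 | N,N'-bis(p-toluenesulfonyl)hydrazine | Cc1ccc(cc1)S(=O)(=O)NNS(=O)(=O)c1ccc(C)cc1 | starting material
7 | (2Z)-3-[4-(benzyloxy)-3-methoxyphenyl]prop-2-en-1-yl bromoacetate | BrCC(=O)OC/C=C\c1ccc(OCc2ccccc2)c(OC)c1 | intermediate
8 | (2Z)-3-[4-(benzyloxy)-3-methoxyphenyl]prop-2-en-1-yl diazoacetate | [N-]=[N+]=CC(=O)OC/C=C\c1ccc(OCc2ccccc2)c(OC)c1 | intermediate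
9 | (1S,5R,6S)-6-[4-(benzyloxy)-3-methoxyphenyl]-3-oxabicyclo[3.1.0]hexan-2-one (aryl endo) | O=C1[C@H]2[C@@H](c3ccc(OCc4ccccc4)c(OC)c3)[C@H]2CO1 | intermediate
10 | formaldehyde (supplied as paraformaldehyde) | C=O | starting material
11 | (1R,5R,6S)-6-[4-(benzyloxy)-3-methoxyphenyl]-3,7-dioxabicyclo[3.3.0]octan-2-one (cis-fused, aryl exo) | O=C1[C@H]2CO[C@H](c3ccc(OCc4ccccc4)c(OC)c3)[C@H]2CO1 | intermediate
12 | 2-(phenylsulfonyl)-3-phenyloxaziridine | O=S(=O)(c1ccccc1)N1OC1c1ccccc1 | starting material
13 | (1S,5R,6S)-6-[4-(benzyloxy)-3-methoxyphenyl]-1-hydroxy-3,7-dioxabicyclo[3.3.0]octan-2-one | O=C1[C@@]2(O)CO[C@H](c3ccc(OCc4ccccc4)c(OC)c3)[C@H]2CO1 | intermediate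
14 | 4-bromo-2-methoxyphenol | COc1cc(Br)ccc1O | starting material
15 | tert-butyldimethylsilyl chloride | CC(C)(C)[Si](C)(C)Cl | starting material
16 | (4-bromo-2-methoxyphenoxy)(tert-butyl)dimethylsilane | COc1cc(Br)ccc1O[Si](C)(C)C(C)(C)C | intermediate
17 | {4-[(tert-butyldimethylsilyl)oxy]-3-methoxyphenyl}lithium | [Li]c1ccc(O[Si](C)(C)C(C)(C)C)c(OC)c1 | intermediate
18 | {(3S,4R,5S)-5-[4-(benzyloxy)-3-methoxyphenyl]-3-hydroxy-4-(hydroxymethyl)oxolan-3-yl}{4-[(tert-butyldimethylsilyl)oxy]-3-methoxyphenyl}methanone (open form of its cyclic hemiketal) | O=C(c1ccc(O[Si](C)(C)C(C)(C)C)c(OC)c1)[C@@]1(O)CO[C@H](c2ccc(OCc3ccccc3)c(OC)c2)[C@H]1CO | intermediate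
19 | (3S,4R,5S)-5-[4-(benzyloxy)-3-methoxyphenyl]-3-[{4-[(tert-butyldimethylsilyl)oxy]-3-methoxyphenyl}(hydroxy)methyl]-4-(hydroxymethyl)oxolan-3-ol (both carbinol epimers) | OC(c1ccc(O[Si](C)(C)C(C)(C)C)c(OC)c1)[C@@]1(O)CO[C@H](c2ccc(OCc3ccccc3)c(OC)c2)[C@H]1CO | intermediate
20 | p-quinone methide of 21 (exocyclic C=C at the benzylic carbon, oxolane centres as in 21) | COC1=CC(=C[C@@]2(O)CO[C@H](c3ccc(OCc4ccccc4)c(OC)c3)[C@H]2CO)C=CC1=O | intermediate
21 | (3S,4R,5S)-5-[4-(benzyloxy)-3-methoxyphenyl]-3-[(4-hydroxy-3-methoxyphenyl)methyl]-4-(hydroxymethyl)oxolan-3-ol | COc1cc(C[C@@]2(O)CO[C@H](c3ccc(OCc4ccccc4)c(OC)c3)[C@H]2CO)ccc1O | intermediate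
22 | iodine | II | starting material
23 | (3S,4R,5S)-5-[4-(benzyloxy)-3-methoxyphenyl]-3-[(4-hydroxy-3-iodo-5-methoxyphenyl)methyl]-4-(hydroxymethyl)oxolan-3-ol | COc1cc(C[C@@]2(O)CO[C@H](c3ccc(OCc4ccccc4)c(OC)c3)[C@H]2CO)cc(I)c1O | intermediate
24 | acetic anhydride | CC(=O)OC(C)=O | starting material
25 | 4-{[(3S,4R,5S)-5-[4-(benzyloxy)-3-methoxyphenyl]-3-hydroxy-4-(hydroxymethyl)oxolan-3-yl]methyl}-2-methoxyphenyl acetate | COc1cc(C[C@@]2(O)CO[C@H](c3ccc(OCc4ccccc4)c(OC)c3)[C@H]2CO)ccc1OC(C)=O | intermediate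
26 | 4-{[(3S,4R,5S)-3-hydroxy-5-(4-hydroxy-3-methoxyphenyl)-4-(hydroxymethyl)oxolan-3-yl]methyl}-2-methoxyphenyl acetate | COc1cc(C[C@@]2(O)CO[C@H](c3ccc(O)c(OC)c3)[C@H]2CO)ccc1OC(C)=O | intermediate
27 | 4-{[(3S,4R,5S)-3-hydroxy-5-(4-hydroxy-3-iodo-5-methoxyphenyl)-4-(hydroxymethyl)oxolan-3-yl]methyl}-2-methoxyphenyl acetate | COc1cc(C[C@@]2(O)CO[C@H](c3cc(I)c(O)c(OC)c3)[C@H]2CO)ccc1OC(C)=O | intermediate
28 | bis(pinacolato)diboron | CC1(C)OB(OC1(C)C)B1OC(C)(C)C(C)(C)O1 | starting material
29 | pinacol boronate of 23 (Bpin in place of iodine) | COc1cc(C[C@@]2(O)CO[C@H](c3ccc(OCc4ccccc4)c(OC)c3)[C@H]2CO)cc(B3OC(C)(C)C(C)(C)O3)c1O | intermediate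
30 | biaryl from 29 and 27, still carrying the aryl acetate and the benzyl ether | COc1cc(C[C@@]2(O)CO[C@H](c3cc(OC)c(O)c(-c4cc(C[C@@]5(O)CO[C@H](c6ccc(OCc7ccccc7)c(OC)c6)[C@H]5CO)cc(OC)c4O)c3)[C@H]2CO)ccc1OC(C)=O | intermediate
31 | mono-benzyl ether of the target (benzyl on the 5-aryl phenol of the half joined through its benzyl ring) | COc1cc(C[C@@]2(O)CO[C@H](c3cc(OC)c(O)c(-c4cc(C[C@@]5(O)CO[C@H](c6ccc(OCc7ccccc7)c(OC)c6)[C@H]5CO)cc(OC)c4O)c3)[C@H]2CO)ccc1O | intermediate
32 | CNP0269573.1, the 5,5'-biaryl of two (3S,4R,5S)-olivil units, one joined through its 5-aryl ring and one through its benzyl ring | COc1cc(C[C@@]2(O)CO[C@H](c3cc(OC)c(O)c(-c4cc(C[C@@]5(O)CO[C@H](c6ccc(O)c(OC)c6)[C@H]5CO)cc(OC)c4O)c3)[C@H]2CO)ccc1O | target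

**Totals and risks**

Total step count: 15. Longest linear sequence: 13 steps (1–6, 8, 9, 11–15).

Steps most likely to fail:

1. Step 5. The single lactone acceptor may activate the cyclopropane too weakly, so that ring opening with proton loss to a styrene, or hydroxymethylation of the electron-rich arene by formaldehyde, outruns the annulation. The fallback uses the classical doubly activated substrate class and sets out from 4. Acylation with methyl malonyl chloride and pyridine would give the mixed malonate F1, and diazo transfer with 4-acetamidobenzenesulfonyl azide and Et3N would give the diazomalonate F2. Intramolecular cyclopropanation with CuOTf and a C2-symmetric bis(oxazoline) ligand would give the cyclopropane lactone ester F3; its enantiomeric purity would have to be secured at this stage, for example by crystallisation. The Sn(OTf)2-catalysed [3+2] annulation with paraformaldehyde would give the furofuranone ester F4, and Krapcho dealkoxycarbonylation (LiCl, wet DMSO, 140 °C), whose bridgehead protonation can only give the cis-fused lactone, returns to the route at 11.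

2. Step 9. The quinone methide may be diverted by a 1,2-shift driven by the neighbouring tertiary alkoxide, or by intramolecular alkoxide capture, before hydride is delivered. The fallback sets out from 18 and removes the benzylic oxygen by a radical path. Reduction with NaBH4 at 0 °C and isolation gives 19; silylation of the primary alcohol (t-BuMe2SiCl, imidazole) would give the bis-silyl ether F5; 1,1'-thiocarbonyldiimidazole would close the 1,2-diol to the cyclic thionocarbonate F6. Barton–McCombie-type reduction (Bu3SnH, AIBN, toluene, 80 °C) cleaves towards the benzylic radical and, after basic hydrolysis of the residual thiolcarbonate, would give the deoxygenated bis-silyl ether F7; Bu4NF then returns to the route at 21.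

3. Step 14. Protodeboronation of the ortho-hydroxyaryl boronate and inhibition of the palladium catalyst by the two free ortho-phenols may stop the cross-coupling. The fallback sets out from 23 and masks the phenol of the boron partner. Benzylation (BnBr, K2CO3, acetone) would give the O-benzyl iodide F8, and Miyaura borylation with isolation would give the boronate F9. Suzuki–Miyaura coupling of F9 with 27 (Pd(OAc)2, SPhos, aq K3PO4, acetate cleaved in the same flask) would give the bis-benzyl ether F10, and hydrogenolysis as in step 15 removes both benzyl groups and returns to the route at 32.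

Further compounds
F1 | step 5 | (2Z)-3-[4-(benzyloxy)-3-methoxyphenyl]prop-2-en-1-yl methyl malonate | COC(=O)CC(=O)OC/C=C\c1ccc(OCc2ccccc2)c(OC)c1
F2 | step 5 | (2Z)-3-[4-(benzyloxy)-3-methoxyphenyl]prop-2-en-1-yl methyl 2-diazomalonate | COC(=O)C(=[N+]=[N-])C(=O)OC/C=C\c1ccc(OCc2ccccc2)c(OC)c1
F3 | step 5 | methyl 6-endo-[4-(benzyloxy)-3-methoxyphenyl]-2-oxo-3-oxabicyclo[3.1.0]hexane-1-carboxylate, ring centres as in 9 | O=C1[C@@]2(C(=O)OC)[C@@H](c3ccc(OCc4ccccc4)c(OC)c3)[C@H]2CO1
F4 | step 5 | methyl 6-exo-[4-(benzyloxy)-3-methoxyphenyl]-2-oxo-3,7-dioxabicyclo[3.3.0]octane-1-carboxylate, cis-fused, ring centres as in 11 | O=C1[C@@]2(C(=O)OC)CO[C@H](c3ccc(OCc4ccccc4)c(OC)c3)[C@H]2CO1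
F5 | step 9 | primary tert-butyldimethylsilyl ether of 19 | OC(c1ccc(O[Si](C)(C)C(C)(C)C)c(OC)c1)[C@@]1(O)CO[C@H](c2ccc(OCc3ccccc3)c(OC)c2)[C@H]1CO[Si](C)(C)C(C)(C)C
F6 | step 9 | cyclic thionocarbonate of the tertiary and benzylic hydroxyls of F5 | S=C1OC(c2ccc(O[Si](C)(C)C(C)(C)C)c(OC)c2)[C@]2(CO[C@H](c3ccc(OCc4ccccc4)c(OC)c3)[C@H]2CO[Si](C)(C)C(C)(C)C)O1
F7 | step 9 | bis(tert-butyldimethylsilyl) ether of 21 (phenol and primary alcohol) | COc1cc(C[C@@]2(O)CO[C@H](c3ccc(OCc4ccccc4)c(OC)c3)[C@H]2CO[Si](C)(C)C(C)(C)C)ccc1O[Si](C)(C)C(C)(C)C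
F8 | step 14 | O-benzyl ether of 23 at the iodinated phenol | COc1cc(C[C@@]2(O)CO[C@H](c3ccc(OCc4ccccc4)c(OC)c3)[C@H]2CO)cc(I)c1OCc1ccccc1
F9 | step 14 | pinacol boronate of F8 (Bpin in place of iodine) | COc1cc(C[C@@]2(O)CO[C@H](c3ccc(OCc4ccccc4)c(OC)c3)[C@H]2CO)cc(B3OC(C)(C)C(C)(C)O3)c1OCc1ccccc1
F10 | step 14 | bis-benzyl ether of the target (both phenols of the half joined through its benzyl ring) | COc1cc(C[C@@]2(O)CO[C@H](c3cc(OC)c(O)c(-c4cc(C[C@@]5(O)CO[C@H](c6ccc(OCc7ccccc7)c(OC)c6)[C@H]5CO)cc(OC)c4OCc4ccccc4)c3)[C@H]2CO)ccc1O
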